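**Retrosynthetic overview**
1. 24 ⇐ 23 ⇐ 22: the end game is unmasking only. The ring A benzyl ether goes by hydrogenolysis and the side-chain acetonide by mild aqueous acid.
2. 22 ⇐ 21: the C9 CH2OH group comes from reductive removal of an oxazolidinone auxiliary.
3. Key disconnection C7–C8: a boron-mediated Evans syn-aldol joins aryloxyacetyl imide 18 and O-benzylvanillin 2. The (S)-auxiliary fixes 7R,8R (threo).
4. 18 ⇐ phenol 11 + ethyl bromoacetate + (S)-4-benzyloxazolidinone. 11 ⇐ syringol-derived aryl Grignard + (S)-benzyl glycidyl ether, which fixes C8' as S from the chiral pool.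
5. Rings: no ring of the target is built. Ring A is bought as vanillin and ring B as syringol. Only a temporary dioxolane is closed (step 6) and opened again (step 12).

Assumption: potassium phenoxides formed in equilibrium with K2CO3 and ill-defined borate complexes before quench are not numbered; locants C7–C9 denote the glycerol chain and C7'–C9' the propyl chain on ring B.

**Step 1**
Reactants: 1 vanillin (4-hydroxy-3-methoxybenzaldehyde)
Product: 2 4-(benzyloxy)-3-methoxybenzaldehyde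
Conditions: BnBr, K2CO3, DMF, 60 °C
Reagents that add atoms: benzyl bromide, BrCc1ccccc1
Why: Williamson ether synthesis (SN2 of the phenoxide on benzyl bromide) masks the acidic phenol, which would quench the boron enolate of step 10, as a group that is removable under neutral conditions.

**Step 2**
Reactants: 3 2,6-dimethoxyphenol (syringol)
Product: 4 4-bromo-2,6-dimethoxyphenol
Conditions: NBS (1.05 equiv), NaH (1 mol %), trace MeOH, CHCl3, −45 °C to reflux
Reagents that add atoms: N-bromosuccinimide, O=C1CCC(=O)N1Br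
Why: Electrophilic aromatic bromination under phenoxide catalysis sends bromine para to the OH (both ortho positions carry OMe) rather than to the OMe-activated C3, and the low temperature suppresses dibromination.

**Step 3**
Reactants: 4 4-bromo-2,6-dimethoxyphenol
Product: 5 2-(benzyloxy)-5-bromo-1,3-dimethoxybenzene
Conditions: BnBr, K2CO3, DMF, 60 °C
Reagents that add atoms: benzyl bromide, BrCc1ccccc1
Why: Williamson ether synthesis removes the acidic proton that is incompatible with the Grignard reagent of step 4.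

**Step 4**
Reactants: 5 2-(benzyloxy)-5-bromo-1,3-dimethoxybenzene; 6 (S)-benzyl glycidyl ether, (2S)-2-[(benzyloxy)methyl]oxirane
Product: 9 (2S)-1-(benzyloxy)-3-[4-(benzyloxy)-3,5-dimethoxyphenyl]propan-2-ol, via arylmagnesium bromide 7 (not isolated), via bromomagnesium alkoxide 8 (not isolated)
Conditions: Mg, I2 (cat.), THF, reflux; then CuI (10 mol %), 6, THF, −30 to 0 °C; sat. aq NH4Cl
Reagents that add atoms: none
Why: Grignard formation is followed by copper-catalysed SN2 opening of the epoxide at its unsubstituted carbon, so the C–O bond at the stereocentre is untouched and C8' is taken over as (S) from the chiral-pool epoxide.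

**Step 5**
Reactants: 9 (2S)-1-(benzyloxy)-3-[4-(benzyloxy)-3,5-dimethoxyphenyl]propan-2-ol
Product: 10 4-[(2S)-2,3-dihydroxypropyl]-2,6-dimethoxyphenol
Conditions: H2 (1 atm), 10% Pd/C, EtOH, rt
Reagents that add atoms: none
Why: Catalytic hydrogenolysis cleaves the aryl benzyl ether and the primary alkyl benzyl ether together, and nothing else in 9 is reducible because C8' is not benzylic.

**Step 6**
Reactants: 10 4-[(2S)-2,3-dihydroxypropyl]-2,6-dimethoxyphenol
Product: 11 4-{[(4S)-2,2-dimethyl-1,3-dioxolan-4-yl]methyl}-2,6-dimethoxyphenol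
Conditions: Me2C(OMe)2, PPTS (cat.), acetone, rt
Reagents that add atoms: 2,2-dimethoxypropane, COC(C)(C)OC
Why: Acid-catalysed transketalisation closes the five-membered dioxolane on the 1,2-diol only, since the phenol forms no stable ketal, and C8' is unchanged.

**Step 7**
Reactants: 11 4-{[(4S)-2,2-dimethyl-1,3-dioxolan-4-yl]methyl}-2,6-dimethoxyphenol; 12 ethyl bromoacetate
Product: 13 ethyl 2-(4-{[(4S)-2,2-dimethyl-1,3-dioxolan-4-yl]methyl}-2,6-dimethoxyphenoxy)acetate
Conditions: K2CO3, DMF, 50 °C, N2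
Reagents that add atoms: none
Why: Williamson ether synthesis works here because the hindered but nucleophilic 2,6-dimethoxyphenoxide displaces the very reactive α-bromo ester by SN2, which installs C8 and C9.

**Step 8**
Reactants: 13 ethyl 2-(4-{[(4S)-2,2-dimethyl-1,3-dioxolan-4-yl]methyl}-2,6-dimethoxyphenoxy)acetate
Product: 15 2-(4-{[(4S)-2,2-dimethyl-1,3-dioxolan-4-yl]methyl}-2,6-dimethoxyphenoxy)acetic acid, via lithium carboxylate 14 (not isolated)
Conditions: LiOH·H2O, THF/H2O, rt; then 1 M HCl to pH 3–4, 0 °C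
Reagents that add atoms: lithium hydroxide, [Li+].[OH-]
Why: Saponification (acyl–oxygen ester hydrolysis) is fast for an aryloxyacetate, and the short cold acidification does not harm the acetonide.

**Step 9**
Reactants: 15 2-(4-{[(4S)-2,2-dimethyl-1,3-dioxolan-4-yl]methyl}-2,6-dimethoxyphenoxy)acetic acid; 16 (4S)-4-benzyl-1,3-oxazolidin-2-one
Product: 18 (4S)-4-benzyl-3-[2-(4-{[(4S)-2,2-dimethyl-1,3-dioxolan-4-yl]methyl}-2,6-dimethoxyphenoxy)acetyl]-1,3-oxazolidin-2-one, via pivaloyl mixed anhydride 17 (not isolated)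
Conditions: PivCl, Et3N, THF, −20 °C; then LiCl, 16, −20 °C to rt
Reagents that add atoms: none
Why: In this N-acylation through a mixed pivalic anhydride, the LiCl-activated oxazolidinone attacks the unhindered aryloxyacetyl carbonyl rather than the tert-butyl-shielded one, and no strong base is needed.

**Step 10**
Reactants: 18 (4S)-4-benzyl-3-[2-(4-{[(4S)-2,2-dimethyl-1,3-dioxolan-4-yl]methyl}-2,6-dimethoxyphenoxy)acetyl]-1,3-oxazolidin-2-one; 2 4-(benzyloxy)-3-methoxybenzaldehyde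
Product: 21 (4S)-4-benzyl-3-[(2S,3R)-3-[4-(benzyloxy)-3-methoxyphenyl]-2-(4-{[(4S)-2,2-dimethyl-1,3-dioxolan-4-yl]methyl}-2,6-dimethoxyphenoxy)-3-hydroxypropanoyl]-1,3-oxazolidin-2-one, via Z-dibutylboron enolate 19 (not isolated), via dibutylboron aldolate 20 (not isolated)
Conditions: Bu2BOTf (1.2 equiv), Et3N (1.4 equiv), CH2Cl2, −78 to 0 °C; 2, −78 to 0 °C; pH 7 buffer, MeOH, 30% H2O2, 0 °C
Reagents that add atoms: none
Why: In this Evans syn-aldol reaction, soft enolisation gives the Z-boron enolate, which meets the aldehyde in a closed Zimmerman–Traxler chair on the face away from the auxiliary's benzyl group, so the C7–C8 bond forms as the 2S,3R syn adduct (7R,8R threo after reduction).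

**Step 11**
Reactants: 21 the syn-aldol adduct of step 10
Product: 22 (1R,2R)-1-[4-(benzyloxy)-3-methoxyphenyl]-2-(4-{[(4S)-2,2-dimethyl-1,3-dioxolan-4-yl]methyl}-2,6-dimethoxyphenoxy)propane-1,3-diol
Conditions: LiBH4, H2O (2 equiv), THF, 0 °C; water quench
Reagents that add atoms: none
Why: In this reductive cleavage of the imide, LiBH4 attacks the more electrophilic exocyclic carbonyl and takes it to the primary alcohol without touching C7 or C8, and the C8 descriptor changes from S to R only through the CIP priority switch.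

**Step 12**
Reactants: 22 (1R,2R)-1-[4-(benzyloxy)-3-methoxyphenyl]-2-(4-{[(4S)-2,2-dimethyl-1,3-dioxolan-4-yl]methyl}-2,6-dimethoxyphenoxy)propane-1,3-diol
Product: 23 (1R,2R)-1-[4-(benzyloxy)-3-methoxyphenyl]-2-{4-[(2S)-2,3-dihydroxypropyl]-2,6-dimethoxyphenoxy}propane-1,3-diol
Conditions: AcOH/H2O (4:1), 40 °C; toluene azeotrope
Reagents that add atoms: none
Why: Acid-catalysed acetal hydrolysis cleaves the terminal dioxolane with aqueous acetic acid, which is too weak to ionise the benzylic C7–OH while the ring A phenol is still benzylated, so C7 does not epimerise.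

**Step 13**
Reactants: 23 (1R,2R)-1-[4-(benzyloxy)-3-methoxyphenyl]-2-{4-[(2S)-2,3-dihydroxypropyl]-2,6-dimethoxyphenoxy}propane-1,3-diol
Product: 24 (1R,2R)-2-{4-[(2S)-2,3-dihydroxypropyl]-2,6-dimethoxyphenoxy}-1-(4-hydroxy-3-methoxyphenyl)propane-1,3-diol (target)
Conditions: H2 (1 atm), 10% Pd/C, EtOAc/EtOH, rt, stopped at full conversion
Reagents that add atoms: none
Why: Catalytic hydrogenolysis under neutral conditions at 1 atm cleaves the phenolic benzyl ether much faster than the secondary benzylic C7–OH, so all three stereocentres survive.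

**Compound list**
1 | vanillin | COc1cc(C=O)ccc1O | starting material
2 | 4-(benzyloxy)-3-methoxybenzaldehyde | COc1cc(C=O)ccc1OCc1ccccc1 | intermediate
3 | 2,6-dimethoxyphenol | COc1cccc(OC)c1O | starting material
4 | 4-bromo-2,6-dimethoxyphenol | COc1cc(Br)cc(OC)c1O | intermediate
5 | 2-(benzyloxy)-5-bromo-1,3-dimethoxybenzene | COc1cc(Br)cc(OC)c1OCc1ccccc1 | intermediate
6 | (S)-benzyl glycidyl ether | C1O[C@@H]1COCc1ccccc1 | starting material
7 | [4-(benzyloxy)-3,5-dimethoxyphenyl]magnesium bromide | COc1cc([Mg]Br)cc(OC)c1OCc1ccccc1 | intermediate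
8 | bromomagnesium (2S)-1-(benzyloxy)-3-[4-(benzyloxy)-3,5-dimethoxyphenyl]propan-2-olate | COc1cc(C[C@H](O[Mg]Br)COCc2ccccc2)cc(OC)c1OCc1ccccc1 | intermediate
9 | (2S)-1-(benzyloxy)-3-[4-(benzyloxy)-3,5-dimethoxyphenyl]propan-2-ol | COc1cc(C[C@H](O)COCc2ccccc2)cc(OC)c1OCc1ccccc1 | intermediate
10 | 4-[(2S)-2,3-dihydroxypropyl]-2,6-dimethoxyphenol | COc1cc(C[C@H](O)CO)cc(OC)c1O | intermediate
11 | 4-{[(4S)-2,2-dimethyl-1,3-dioxolan-4-yl]methyl}-2,6-dimethoxyphenol | COc1cc(C[C@H]2COC(C)(C)O2)cc(OC)c1O | intermediate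
12 | ethyl bromoacetate | CCOC(=O)CBr | starting material
13 | ethyl 2-(4-{[(4S)-2,2-dimethyl-1,3-dioxolan-4-yl]methyl}-2,6-dimethoxyphenoxy)acetate | CCOC(=O)COc1c(OC)cc(C[C@H]2COC(C)(C)O2)cc1OC | intermediate
14 | lithium 2-(4-{[(4S)-2,2-dimethyl-1,3-dioxolan-4-yl]methyl}-2,6-dimethoxyphenoxy)acetate | [Li+].[O-]C(=O)COc1c(OC)cc(C[C@H]2COC(C)(C)O2)cc1OC | intermediate
15 | 2-(4-{[(4S)-2,2-dimethyl-1,3-dioxolan-4-yl]methyl}-2,6-dimethoxyphenoxy)acetic acid | OC(=O)COc1c(OC)cc(C[C@H]2COC(C)(C)O2)cc1OC | intermediate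
16 | (4S)-4-benzyl-1,3-oxazolidin-2-one | O=C1N[C@@H](Cc2ccccc2)CO1 | starting material
17 | mixed anhydride of 15 and pivalic acid | CC(C)(C)C(=O)OC(=O)COc1c(OC)cc(C[C@H]2COC(C)(C)O2)cc1OC | intermediate
18 | (4S)-4-benzyl-3-[2-(4-{[(4S)-2,2-dimethyl-1,3-dioxolan-4-yl]methyl}-2,6-dimethoxyphenoxy)acetyl]-1,3-oxazolidin-2-one | O=C(COc1c(OC)cc(C[C@H]2COC(C)(C)O2)cc1OC)N1C(=O)OC[C@@H]1Cc1ccccc1 | intermediate
19 | (Z)-dibutylboron enolate of 18 | CCCCB(CCCC)O/C(=C\Oc1c(OC)cc(C[C@H]2COC(C)(C)O2)cc1OC)N1C(=O)OC[C@@H]1Cc1ccccc1 | intermediate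
20 | C7-O-dibutylboron aldolate of 21 | COc1cc([C@@H](OB(CCCC)CCCC)[C@@H](C(=O)N2C(=O)OC[C@@H]2Cc2ccccc2)Oc2c(OC)cc(C[C@H]3COC(C)(C)O3)cc2OC)ccc1OCc1ccccc1 | intermediate
21 | (4S)-4-benzyl-3-[(2S,3R)-3-[4-(benzyloxy)-3-methoxyphenyl]-2-(4-{[(4S)-2,2-dimethyl-1,3-dioxolan-4-yl]methyl}-2,6-dimethoxyphenoxy)-3-hydroxypropanoyl]-1,3-oxazolidin-2-one | COc1cc([C@@H](O)[C@@H](C(=O)N2C(=O)OC[C@@H]2Cc2ccccc2)Oc2c(OC)cc(C[C@H]3COC(C)(C)O3)cc2OC)ccc1OCc1ccccc1 | intermediate
22 | (1R,2R)-1-[4-(benzyloxy)-3-methoxyphenyl]-2-(4-{[(4S)-2,2-dimethyl-1,3-dioxolan-4-yl]methyl}-2,6-dimethoxyphenoxy)propane-1,3-diol | COc1cc([C@@H](O)[C@@H](CO)Oc2c(OC)cc(C[C@H]3COC(C)(C)O3)cc2OC)ccc1OCc1ccccc1 | intermediate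
23 | (1R,2R)-1-[4-(benzyloxy)-3-methoxyphenyl]-2-{4-[(2S)-2,3-dihydroxypropyl]-2,6-dimethoxyphenoxy}propane-1,3-diol | COc1cc([C@@H](O)[C@@H](CO)Oc2c(OC)cc(C[C@H](O)CO)cc2OC)ccc1OCc1ccccc1 | intermediate
24 | (1R,2R)-2-{4-[(2S)-2,3-dihydroxypropyl]-2,6-dimethoxyphenoxy}-1-(4-hydroxy-3-methoxyphenyl)propane-1,3-diol | COc1cc([C@@H](O)[C@@H](CO)Oc2c(OC)cc(C[C@H](O)CO)cc2OC)ccc1O | target

**Totals**
- Total step count: 13.
- Longest linear sequence: 12 (steps 2–13, from syringol). Step 1 is a one-step side branch.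

**Three steps most likely to fail**

*Step 4 (aryl Grignard / epoxide opening).*
- Risk: sluggish magnesium insertion into the electron-rich bromide, or halohydrin formation in place of C–C coupling.
- The fallback sets out from 5 and comes back at 10. It builds the chain as an olefin and sets C8' by catalysis instead of from the chiral pool.
- Stille coupling of 5 with allyltributylstannane (Pd(PPh3)4, zerovalent palladium, toluene, 100 °C) gives 5-allyl-2-(benzyloxy)-1,3-dimethoxybenzene F1.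
- mCPBA (NaHCO3, CH2Cl2, 0 °C) then gives racemic 2-[4-(benzyloxy)-3,5-dimethoxybenzyl]oxirane F2.
- Jacobsen hydrolytic kinetic resolution follows, with (R,R)-(salen)Co(OAc) and 0.45 equiv of water. The cobalt is trivalent, and salen is the dianion of N,N'-bis(3,5-di-tert-butylsalicylidene)cyclohexane-1,2-diamine.
- This hydrolyses only the (S)-epoxide, at its terminal carbon, to (2S)-3-[4-(benzyloxy)-3,5-dimethoxyphenyl]propane-1,2-diol F3.
- F3 is separated by chromatography from unreacted (2R)-2-[4-(benzyloxy)-3,5-dimethoxybenzyl]oxirane F4.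
- Hydrogenolysis of F3 (H2, 10% Pd/C, EtOH) gives 10.

*Step 10 (Evans aldol).*
- Risk: the bulky, Lewis-basic 2,6-dimethoxyphenoxy group may slow enolisation, and the electron-rich aldehyde may give low conversion, eroded selectivity or retro-aldol.
- The fallback sets out from 13 and 2 and comes back at 22. It keeps the same C7–C8 bond formation but moves stereocontrol to a later catalytic reduction.
- LDA (THF, −78 °C) converts 13 into the lithium enolate of 13 F5.
- F5 adds to 2 to give ethyl 3-[4-(benzyloxy)-3-methoxyphenyl]-2-(4-{[(4S)-2,2-dimethyl-1,3-dioxolan-4-yl]methyl}-2,6-dimethoxyphenoxy)-3-hydroxypropanoate, a mixture at C7/C8, F6.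
- Dess–Martin periodinane oxidises F6 to the configurationally labile ethyl 3-aryl-2-aryloxy-3-oxopropanoate F7.
- Noyori-type asymmetric transfer hydrogenation with dynamic kinetic resolution follows (RuCl(p-cymene)[(S,S)-TsDPEN], HCO2H/Et3N 5:2, 30 °C). By the usual aryl-ketone model this should give 7R together with the syn relationship.
- The product is ethyl (2S,3R)-3-[4-(benzyloxy)-3-methoxyphenyl]-2-(4-{[(4S)-2,2-dimethyl-1,3-dioxolan-4-yl]methyl}-2,6-dimethoxyphenoxy)-3-hydroxypropanoate F8.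
- LiBH4 (THF/MeOH, 0 °C) reduces F8 to 22.

*Step 12 (acid removal of the acetonide next to an electron-rich benzylic alcohol).*
- Risk: partial ionisation at C7, which would epimerise threo to erythro, or acetonide migration onto the 7,9-diol.
- The fallback sets out from 21 and comes back at 23. It reverses the order of events, so the acid step runs while the C7 carbinol is still β to the electron-withdrawing imide carbonyl, which destabilises a C7 cation.
- Treating 21 with AcOH/H2O (4:1, 40 °C) gives (4S)-4-benzyl-3-[(2S,3R)-3-[4-(benzyloxy)-3-methoxyphenyl]-2-{4-[(2S)-2,3-dihydroxypropyl]-2,6-dimethoxyphenoxy}-3-hydroxypropanoyl]-1,3-oxazolidin-2-one F9.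
- Excess LiBH4 (THF/H2O, 0 °C) then removes the auxiliary reductively and gives 23 directly.

**Further compounds**
F1 | step 4 | 5-allyl-2-(benzyloxy)-1,3-dimethoxybenzene | C=CCc1cc(OC)c(OCc2ccccc2)c(OC)c1
F2 | step 4 | racemic 2-[4-(benzyloxy)-3,5-dimethoxybenzyl]oxirane | COc1cc(CC2CO2)cc(OC)c1OCc1ccccc1
F3 | step 4 | (2S)-3-[4-(benzyloxy)-3,5-dimethoxyphenyl]propane-1,2-diol | COc1cc(C[C@H](O)CO)cc(OC)c1OCc1ccccc1
F4 | step 4 | (2R)-2-[4-(benzyloxy)-3,5-dimethoxybenzyl]oxirane | COc1cc(C[C@@H]2CO2)cc(OC)c1OCc1ccccc1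
F5 | step 10 | lithium enolate of 13 | [Li+].CCOC([O-])=COc1c(OC)cc(C[C@H]2COC(C)(C)O2)cc1OC
F6 | step 10 | ethyl 3-[4-(benzyloxy)-3-methoxyphenyl]-2-(4-{[(4S)-2,2-dimethyl-1,3-dioxolan-4-yl]methyl}-2,6-dimethoxyphenoxy)-3-hydroxypropanoate, mixture at C7/C8 | CCOC(=O)C(Oc1c(OC)cc(C[C@H]2COC(C)(C)O2)cc1OC)C(O)c1ccc(OCc2ccccc2)c(OC)c1
F7 | step 10 | ethyl 3-[4-(benzyloxy)-3-methoxyphenyl]-2-(4-{[(4S)-2,2-dimethyl-1,3-dioxolan-4-yl]methyl}-2,6-dimethoxyphenoxy)-3-oxopropanoate | CCOC(=O)C(Oc1c(OC)cc(C[C@H]2COC(C)(C)O2)cc1OC)C(=O)c1ccc(OCc2ccccc2)c(OC)c1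
F8 | step 10 | ethyl (2S,3R)-3-[4-(benzyloxy)-3-methoxyphenyl]-2-(4-{[(4S)-2,2-dimethyl-1,3-dioxolan-4-yl]methyl}-2,6-dimethoxyphenoxy)-3-hydroxypropanoate | COc1cc([C@@H](O)[C@@H](C(=O)OCC)Oc2c(OC)cc(C[C@H]3COC(C)(C)O3)cc2OC)ccc1OCc1ccccc1
F9 | step 12 | (4S)-4-benzyl-3-[(2S,3R)-3-[4-(benzyloxy)-3-methoxyphenyl]-2-{4-[(2S)-2,3-dihydroxypropyl]-2,6-dimethoxyphenoxy}-3-hydroxypropanoyl]-1,3-oxazolidin-2-one | COc1cc([C@@H](O)[C@@H](C(=O)N2C(=O)OC[C@@H]2Cc2ccccc2)Oc2c(OC)cc(C[C@H](O)CO)cc2OC)ccc1OCc1ccccc1
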